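- Substrate charged is the fixed yardstick: each reading splits it into substrate still there and substrate consumed.

the same everywhere: substrate 11 mM

| flask | partner | free catalyst | remark | time |
|---|---|---|---|---|
| epsilon | 15 mM (fed, over 40 s) | 9.8 µM | run made earlier; the fed solution adds 0.10 times the starting volume |  |
| theta | 33 mM (fed, over 40 s) | 9.8 µM | run made earlier; the fed solution adds 0.10 times the starting volume |  |
| alpha | 22 mM (fed, over 40 s) | 20 µM | run made earlier; the fed solution adds 0.10 times the starting volume |  |
| flask | 22.0 mM (fed, over 40 s) | 9.8 µM | the fed solution adds 0.10 times the starting volume | 2.0 h |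

| run | time / min | target / % | substrate / % |
|---|---|---|---|
| epsilon | 2.50 | 13.3 | 71.3 |
| epsilon | 8.00 | 24.9 | 15.9 |
| epsilon | 30.0 | 18.1 | 0 |
| epsilon | 90.0 | 5.8 | 0.4 |
| theta | 2.50 | 17.1 | 61.3 |
| theta | 8.00 | 26.0 | 6.7 |
| theta | 30.0 | 4.0 | 0 |
| theta | 90.0 | 0.4 | 0 |
| alpha | 2.50 | 31.7 | 39.1 |
| alpha | 8.00 | 39.2 | 0 |
| alpha | 30.0 | 15.1 | 0 |
| alpha | 90.0 | 1.8 | 0.3 |

(scatter of a reading: 0.3 percentage points)

- charges are per starting volume, the dose included; the dosed solution carries all of it

- when, up to 2.0 h, the flask holds most target
- the amount of target, in percent of the substrate charged, at that time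

- The bench rule first: the flask holds 2.00 equivalents of partner, so substrate is the limiting reagent, and I count one target per substrate consumed.
- A ratio of readings shows where that stops. In epsilon, target per substrate consumed is 46.3 % at 2.50 min and 29.6 % at 8.00 min, lower and far from the rule's one.
- So I follow one molecule through two forks: substrate must become target, and target must then stay target.
- Theta gives 27.9 % at 8.00 min. Placing the flask between the two runs by its [partner] charge gives 28.9 %, the keep share, meaning target per substrate consumed at that reading.
- My own reckoning gives an estimated bracket for the flask's peak. Interpolated flask substrate at 8.00 min is 12.3 %, which gives 25.3 % target. If the flask's share keeps falling after that reading, its target stays below 28.9 % even with substrate consumed to the end.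
- The forecast says “the flask should peak near 9 min”: 0.15 h (0.12 h to 0.19 h) and 27 % (25.5 % to 29 %). Its 27 % lies inside my bracket, and both rest on the same readings.
- The flask peaks at 0.150 h with 27.5 % target.

    partner + target → over-reaction product (k = 0.0810 /M/s)
    catalyst intermediate D → free catalyst + target (k = 25.0 /s)
    substrate + target → side product (k = 0.810 /M/s)
    catalyst intermediate A ⇌ catalyst intermediate B (K = 2.90, k = 14.0 /s)
    catalyst intermediate C → catalyst intermediate D (k = 14.0 /s)
    partner + catalyst intermediate B ⇌ catalyst intermediate C (K = 2800 /M, k = 410 /M/s)
    substrate + free catalyst → catalyst intermediate A (k = 1000 /M/s)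

- At that time the flask still holds 5.48 % substrate, and the keep share applied to the substrate consumed gives 27.3 %. For a neighbour flask, the same recipe with 55 mM of partner, the same line carried past theta's charge estimates a keep share of 25.7 %, and that neighbour flask holds 22.6 % target at its best.

The numbers in the tables stem from a simulated flask for substances that don't exist; scatter was added.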